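The constants used here are those of an exercise.

One unit here is the whole Q charged: Q, L and X are fractions of it, so L starts at 0.500 in the north-west flask and at 2.00 in the north-east flask.

| setting | north-west | west | south-east | north-east |
|---|---|---|---|---|
| Q | 20 mM | 20 mM | 20 mM | 20 mM |
| L | 10.0 mM | 15.0 mM | 25.0 mM | 40.0 mM |
| time | 8.0 min | 8.0 min | 8.0 min | 8.0 min |

    Q + L → J + D (k1 = 0.894 M⁻¹ s⁻¹)
    Q + D → Q.D (k2 = 8.59 M⁻¹ s⁻¹)
    X + L → J + G (k3 = 0.822 M⁻¹ s⁻¹)
    D + L → J + X (k4 = 8.42 M⁻¹ s⁻¹)

- in percentages every species weighs as the Q in it: one Q.D counts as two
- "hardly changes" means that all values lie within two and a half points (for a concentration: within two and a half percent of the largest)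
- run time (north-west): 8.0 min

- amount of X at the end, in percent of the Q charged for north-west, west, south-east, north-east, in this order
- the course of these numbers from the first flask to the last (rises all the way / falls all the way / falls, then rises / rises, then falls / hardly changes)

A reckoning by hand, one process at a time:

1. First exchange (Q + L). Q gives D, and in the north-west flask Q has a half-life of 1.3 min by this step alone, with L as charged. This step makes no X.

2. Add capture (Q + D) and second exchange (D + L). In the north-west flask, D has a half-life of 0.067 min by capture alone and 0.14 min by second exchange alone, the other concentrations as charged. Both are shorter than the half-life of Q, so D is treated as a steady-state intermediate. Let h be the capture constant over the second-exchange constant, 1.02. The share of D that becomes X, a selectivity, is then f = L/(L + h·Q). At the charges, f is 0.329 in the north-west flask and 0.662 in the north-east flask.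

3. Add third exchange (X + L). Feed and drain of X both carry L, so L cancels from their balance. Let r be the feed ratio, the first-exchange constant over the third-exchange constant, 1.09. X stops rising at the ceiling C = r·f·Q = r·Q·L/(L + h·Q). Above C, X falls while L stands. For L far below h·Q, C tends to r·L/h. For L far above h·Q, C tends to r·Q. Joined, with r and h close to 1, C follows the smaller of Q and L.

4. At the charges, C is 0.358 in the north-west flask and 0.720 in the north-east flask. In the north-west flask L is the smaller charge, so C is expected to sink with L, but the drain on X needs L too, so X is expected to level off above C. In the north-east flask L is the larger charge, so C is expected to sink with Q while L goes on draining X. This reckoning commits to a row that rises, then falls, and gives no figure for each flask.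

The forecast gives 7%, 12%, 14% and 4%, a row that rises, then falls. Its ground for the north-east flask is that “L outlasts Q and slowly drains X to G”.

X ends at 6.15%, 9.81%, 13.0% and 7.52% of the Q charged, so the row rises, then falls, turning at L charged at 25 mM. In the north-west flask at 4.00 min, C from the standing Q and L is 2.81%, below X at 6.38%. A run to 80.0 min makes no difference to X at the end in the north-west flask. In the north-east flask at 8.00 min, C is 1.59%, below X at 7.52%, and after 80.0 min X stands at 0.467%.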